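Turning percent into millimolar is the easy step: amber makes 7.19 mM d⁻¹ of product over its full 3.00 d, and teal makes 6.75 mM d⁻¹ over its first 1.04 d, nearly the same rate from charges of 52 mM and 26 mM of starting material. A nearly constant rate of this kind is called pseudo-zero-order. Between teal and green the partner charge changes the reading little: at 3.00 d, green with 110 mM reads 3.7 percentage points above teal with 73 mM.

| flask | starting material | partner | free catalyst | remark | time |
|---|---|---|---|---|---|
| teal | 26 mM | 73 mM | 1.3 mM | run made earlier |  |
| green | 26 mM | 110 mM | 1.3 mM | run made earlier |  |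
| amber | 52 mM | 52 mM | 1.3 mM | run made earlier |  |
| flask | 26 mM | 52.0 mM | 1.3 mM |  | 2.5 d |

| run | time / d | product / % | starting material / % |
|---|---|---|---|
| teal | 0.250 | 4.9 | 94.6 |
| teal | 0.417 | 8.5 | 89.9 |
| teal | 0.625 | 15.7 | 86.3 |
| teal | 1.04 | 27.0 | 75.3 |
| teal | 1.67 | 40.4 | 58.9 |
| teal | 3.00 | 64.9 | 33.3 |
| green | 0.250 | 7.8 | 92.8 |
| green | 0.417 | 11.7 | 89.3 |
| green | 0.625 | 17.1 | 81.7 |
| green | 1.04 | 27.1 | 72.9 |
| green | 1.67 | 42.7 | 56.5 |
| green | 3.00 | 68.6 | 30.1 |
| amber | 0.250 | 3.7 | 97.4 |
| amber | 0.417 | 4.8 | 94.4 |
| amber | 0.833 | 11.7 | 87.1 |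
| amber | 1.67 | 23.0 | 73.4 |
| amber | 3.00 | 41.5 | 59.2 |

(standard deviation of a reading: 1 percentage point)

- amount of product in percent of the starting material charged, at 12 h, 30 h and 2.5 d

The new flask can be reckoned in two ways. Amber has the flask's partner charge, and its straight line gives 18.0 mM at 2.5 d, or 69.2% of the flask's charge. Teal has the flask's starting-material charge, and interpolating its readings gives 55.7%. The two part by 14 points, and the line is the one that cheats: amber still holds 30.8 mM at its last reading, more than the flask's whole charge of 26 mM, whereas teal's late rate has sunk to 4.79 mM d⁻¹.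

The slowing is a correction to the line. With rate = V c/(K + c), where c is c(starting material) and V the ceiling rate, V × time equals product formed plus K ln(charge/c), and K is the slowing constant, the c(starting material) at which the rate stands at 0.5 of its ceiling. Setting aside the difference in partner charge, the readings at 3.00 d in teal and amber give K = 8.18 mM and V = 8.62 mM d⁻¹. The ceiling line reaches 21.5 mM at 2.5 d; the correction, taken at teal's conversion, is 6.66 mM, which leaves 57.3%. This lies close to teal's interpolation, but the correction was taken from that interpolation, so the closeness is no check. The reckoning here commits to about 55.7% at 2.5 d, and teal's interpolation gives 11.4% at 12 h and 31.5% at 30 h.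

The forecast, on the ground “This points to a nearly saturated catalyst”, gives 12%, 29% and 55%.

The flask gives 11.2%, 29.5% and 55.7%.

    partner + free catalyst ⇌ catalyst intermediate A (K = 1100 L mol⁻¹, k = 0.00790 L mol⁻¹ s⁻¹)
    catalyst intermediate D → free catalyst + product (k = 3.50 × 10⁻⁴ s⁻¹)
    catalyst intermediate A → by-product + catalyst intermediate B (k = 2.40 × 10⁻⁴ s⁻¹)
    starting material + catalyst intermediate C ⇌ catalyst intermediate D (K = 55.0 L mol⁻¹, k = 0.0150 L mol⁻¹ s⁻¹)
    catalyst intermediate B → catalyst intermediate C (k = 4.90 × 10⁻⁴ s⁻¹)

At 2.50 d the flask holds 43.7% of its starting material, and catalyst intermediate C has grown from 29.1% of the catalyst charged at 0.250 d to 44.9%. Put into the law with K = 8.18 mM, the 10.9% of starting material that the flask holds at 5.00 d belongs to 4.79 d.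

The runs are calculated for an exercise, noise included.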